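(The earlier runs and the new flask come from a simulation from invented constants, noise included.)

1. As bookkeeper of this flask, I enter each mole of substrate, the limiting reagent, under what it has become.

the same everywhere: substrate 27 mM
- cedar: coupling partner 2 equiv; the very flask that is asked about, followed so far
- flask: coupling partner 2.00 equiv; time 40 min

- cedar (time / min: first product / %, bis adduct / %, substrate / %): 0.667: 38, 2, 65; 1.50: 51, 7, 38; 3.00: 59, 18, 20; 5.00: 60, 28, 10

(each reading ± 1.5 percentage points)

1. equivalents of coupling partner to substrate, everything else as given, that leave most first product at 40 min
2. the amount of first product then, in percent of the substrate charged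
3. the amount of first product with the amounts as given

- the earlier runs were read with a standard deviation of 1.5 percentage points

2. At 5.00 min the flask's entries are substrate 10 %, first product 60 % and bis adduct 28 %. Together they make 98.0 %, so these three entries nearly close the books, given the scatter on each reading.

3. Each first product took one coupling partner and each bis adduct two, so [coupling partner] is 22.7 mM at that reading.

4. The open question is whether first product keeps passing into bis adduct. The readings give 10.8 M⁻¹ at 3.00 min and 20.6 M⁻¹ at 5.00 min, twice as much. I carry this number, the reaction quotient Q = [bis adduct]/([first product][coupling partner]).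

5. The readings end with Q still rising, well short of 40 min, and they show no ceiling, so my reckoning stays a test and gives no figure of its own.

6. The forecast says 1.06 equiv, 61.5 % and, as given, 21 %, the last on the ground that first product, late in the run, “decays second order”. On my two-entry books, that last figure needs Q = 663 M⁻¹, which is 32.2 times the reading at 5.00 min.

7. The flask gives 1.15 equiv, 70.2 % and, as given, 45.1 %.

    substrate + coupling partner → first product (k = 14.8 M⁻¹ min⁻¹)
    coupling partner + first product ⇌ bis adduct (K = 86.0 M⁻¹, k = 4.14 M⁻¹ min⁻¹)
    substrate + first product → side product (k = 0.673 M⁻¹ min⁻¹)

8. From 20.6 M⁻¹ at 5.00 min, Q in this flask reaches 85.5 M⁻¹ at 40.0 min, below 663 M⁻¹ and level with the equilibrium constant of the bis adduct step, 86 M⁻¹, and first product stands at 45.0 % after 400 min. The neighbour flask charged with 68 mM of substrate holds 31.3 % first product and 65.6 % bis adduct, and its Q comes to 86.0 M⁻¹.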